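The numbers in the tables were generated by integration with made-up constants; the scatter is artificial.

Compare the two flasks first: the new flask carries twice the second substrate of the spring run on the same partner charge, so ask how that partner gets divided.

| flask | starting material | partner | second substrate | catalyst | remark | time |
|---|---|---|---|---|---|---|
| spring | 0.43 M | 1.5 equiv | 2.5 equiv (in portions, 4) | 10 mol% | run made earlier; portions every 20 h |  |
| flask | 0.43 M | 1.50 equiv | 5.00 equiv (in portions, 4) | 10 mol% | the portions of second substrate follow each other after 20 h, the first at the start | 15 d |

spring run (percent of the starting material charged)

| time / d | target / % | starting material / % |
|---|---|---|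
| 1.04 | 16.9 | 28.3 |
| 3.00 | 27.9 | 20.8 |
| 5.00 | 32.1 | 21.0 |
| 8.00 | 35.9 | 19.0 |
| 10.0 | 39.9 | 19.9 |
| 15.0 | 41.0 | 19.7 |
| 20.0 | 40.1 | 20.8 |

(each reading ± 1 percentage point)

- the analysis behind the earlier runs scatters by 1 percentage point, standard deviation
- the reaction counts as stopped when no species that holds the starting material changes by six tenths of a point or more over the second half of the time

- at 15 d, what has stopped the reaction, if anything has (it is still moving / all of the starting material has reacted / no working catalyst is left / the partner has run out first)
- how much target there is at 15 d, in percent of the starting material charged

Assume, as my own reckoning, that the spring run's 1.5 equiv of partner ended up divided between target and second substrate, one partner per target, with the reading of 41.0 % target at 15.0 d as the flat end. The target's share of the partner is then 27.3 %. Write that share as parity over parity plus charge, which gives 0.940 equivalents for the parity charge, the charge of second substrate at which this rule divides the partner evenly, a selectivity factor in units of charge.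

Take the spring reading as a first ceiling, since the new flask holds more second substrate. Parity held fixed gives a floor of 23.7 %. I count it as my floor because at that yield the new flask holds 76.3 % of its starting material outside the target, more than the 59.0 % of the spring run, and I let that remainder compete for the partner. Scale parity by that remainder, counted at the floor, to get 1.22 equivalents and a second ceiling of 29.3 %, lower than the first. My answer: the partner stops the flask, with target inside that bracket.

The forecast says no working catalyst is left and 46 % target, within 35 % to 60 %, on the ground that “A plateau with both reactants present points to a dead catalyst”, which places it above my bracket.

The flask gives 29.2 %, and what stopped it: the partner has run out first, with 0.032 % of its charge left.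

    starting material + partner + catalyst → catalyst + target (k = 0.00880 M⁻² min⁻¹)
    second substrate + partner + catalyst → catalyst + second product (k = 0.00500 M⁻² min⁻¹)
    starting material ⇌ dormant form (K = 2.00, k = 0.00120 min⁻¹)

At 15.0 d the partner is the limiting reagent, while 76 % of the second substrate and 100 % of the catalyst remain. Read back from this result, the flask's own parity charge is 1.21 equivalents, above the spring value.

For the neighbour with 3.00 equiv of second substrate, the same reckoning gives a floor of 35.8 % and, with parity 1.02 equivalents, a ceiling of 38.2 %. That flask gives 37.0 %.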